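The route rests on disconnecting the two C–Br bonds at C4' and C6' of ring B, which are all that separate the target from the symmetric bis(3,5-dibromo-2-hydroxyphenyl) ether. Oxidation of that diol to a spiroketal makes ring A a non-aromatic dienone (ketal carbon C1, carbonyl C2) and leaves ring B as an aromatic benzodioxole with oxygens on C1' and C2'. The key step exploits this difference: in one operation electrophilic bromine fills the only two aromatic C–H positions, C4' and C6' of ring B, while the electron-poor dienone is spared. Its precursor is the racemic tetrabromo spiroketal; reductive ketal opening then restores both phenols.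

Key step: step 3

Remark: in the text, unprimed locants are ring A and primed locants ring B of the diphenyl ether, whereas in the spiro names the primed locants belong to the cyclohexadienone (ring B C4' and C6' are benzodioxole C5 and C7); the order in which partly brominated intermediates form is assumed (para before ortho) and affects no isolated compound; 2,2'-oxydiphenol is taken as purchasable.

Step 1
Reactants: 1 2,2'-oxydiphenol; 2 bromine
Product: 6 2,2'-oxybis(4,6-dibromophenol), via monobromide 3 (not isolated), via dibromide 4 (not isolated), via tribromide 5 (not isolated)
Conditions: Br2 (4.1 equiv), AcOH, 15 °C to rt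
Reagents that add atoms: bromine, BrBr
Why: Electrophilic aromatic bromination of a phenol: each hydroxyl outranks the shared diaryl ether oxygen as a donor, so every ring is substituted para and then ortho to its own OH (C5 and C3, the pattern guaiacol-type phenols give), and four equivalents should stop at the tetrabromide because the positions left are meta to OH and flanked by bromine.

Step 2
Reactants: 6 2,2'-oxybis(4,6-dibromophenol)
Product: 7 racemic 3',4,5',6-tetrabromospiro[1,3-benzodioxole-2,1'-cyclohexa-3',5'-dien]-2'-one
Conditions: PhI(OAc)2 (1.05 equiv), CH2Cl2 (0.02 M), 0 °C to rt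
Reagents that add atoms: none
Why: Oxidative dearomatisation of a 2-aryloxyphenol to an ortho-quinone monoketal: the phenol of one ring exchanges onto trivalent iodine, the hydroxyl of the other ring attacks the aryloxy-bearing carbon C1 in a five-membered closure as iodobenzene leaves, and the spiro carbon so formed is an uncontrolled stereocentre (racemate), which is acceptable because step 3 removes its chirality, while the bromine para to the former hydroxyl should slow Diels–Alder dimerisation of the dienone.

Step 3
Reactants: 7 racemic 3',4,5',6-tetrabromospiro[1,3-benzodioxole-2,1'-cyclohexa-3',5'-dien]-2'-one; 2 bromine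
Product: 9 3',4,5,5',6,7-hexabromospiro[1,3-benzodioxole-2,1'-cyclohexa-3',5'-dien]-2'-one, via pentabromo spiroketal 8 (not isolated)
Conditions: Br2 (2.5 equiv), AgOCOCF3 (2.5 equiv), CH2Cl2–CF3CO2H, 0 °C to rt, dark; cyclohexene quench (no reducing wash), filtration of AgBr
Reagents that add atoms: bromine, BrBr
Why: Proposed new method: Br2 and AgOCOCF3 give AgBr and trifluoroacetyl hypobromite, a bromide-free source of electrophilic bromine that should attack the benzodioxole ring of 7 at C5 (C4' of ring B, para to the ring oxygen on C1') and then at C7 (C6' of ring B, ortho to the same oxygen) by ordinary arenium-ion substitution, each event releasing CF3CO2H; the closest known reaction type is electrophilic bromination of 1,3-benzodioxoles and catechol diethers, which has not been run on a spiro-fused ortho-quinone monoketal. No ring closes and no stereocentre is created; the spiro carbon of racemic 7 ceases to be a stereocentre once the benzo ring of 9 carries four bromines. The selectivity needed is ring B over ring A: ring B is still aromatic and oxygen-substituted, whereas ring A is a dienone whose two C=C bonds are conjugated to the carbonyl and each carry a bromine, so it is a poor partner for an electrophile. The ketal should survive the acid formed because ionising a ketal C–O bond would place positive charge on the carbon next to the carbonyl. Silver keeps free bromide out of the flask, since bromide or HBr could add to the dienone and expel the aryloxide, which would reopen the ketal and erase the difference between the rings.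

Step 4
Reactants: 9 3',4,5,5',6,7-hexabromospiro[1,3-benzodioxole-2,1'-cyclohexa-3',5'-dien]-2'-one
Product: 10 3,4,5,6-tetrabromo-2-(3,5-dibromo-2-hydroxyphenoxy)phenol
Conditions: Na2S2O4 (3 equiv), THF–H2O, rt; then 1 M HCl
Reagents that add atoms: none
Why: Reductive cleavage of an ortho-quinone monoketal (the way quinone ketals and alpha-aryloxy ketones are reduced): electron transfer from dithionite to the dienone gives a ketyl radical anion that expels the tetrabromophenoxide from the adjacent ketal carbon, a second electron and protons rearomatise ring A, either of the two symmetry-related ketal C–O bonds of 9 gives the same diphenol, and aryl bromides are inert to dithionite.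

Compound list
1 | 2,2'-oxydiphenol | Oc1ccccc1Oc1ccccc1O | starting material
2 | bromine | BrBr | starting material
3 | 4-bromo-2-(2-hydroxyphenoxy)phenol (monobromide, not isolated) | Oc1ccc(Br)cc1Oc1ccccc1O | intermediate
4 | 2,2'-oxybis(4-bromophenol) (dibromide, not isolated in step 1) | Oc1ccc(Br)cc1Oc1cc(Br)ccc1O | intermediate
5 | 2,4-dibromo-6-(5-bromo-2-hydroxyphenoxy)phenol (tribromide, not isolated) | Oc1c(Br)cc(Br)cc1Oc1cc(Br)ccc1O | intermediate
6 | 2,2'-oxybis(4,6-dibromophenol), the symmetric bis(3,5-dibromo-2-hydroxyphenyl) ether | Oc1c(Br)cc(Br)cc1Oc1cc(Br)cc(Br)c1O | intermediate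
7 | racemic 3',4,5',6-tetrabromospiro[1,3-benzodioxole-2,1'-cyclohexa-3',5'-dien]-2'-one | O=C1C(Br)=CC(Br)=CC12Oc3cc(Br)cc(Br)c3O2 | intermediate
8 | racemic 3',4,5,5',6-pentabromospiro[1,3-benzodioxole-2,1'-cyclohexa-3',5'-dien]-2'-one (not isolated) | O=C1C(Br)=CC(Br)=CC12Oc3cc(Br)c(Br)c(Br)c3O2 | intermediate
9 | 3',4,5,5',6,7-hexabromospiro[1,3-benzodioxole-2,1'-cyclohexa-3',5'-dien]-2'-one (achiral) | O=C1C(Br)=CC(Br)=CC12Oc3c(Br)c(Br)c(Br)c(Br)c3O2 | intermediate
10 | 3,4,5,6-tetrabromo-2-(3,5-dibromo-2-hydroxyphenoxy)phenol (no stereocentre) | Oc1c(Br)cc(Br)cc1Oc1c(O)c(Br)c(Br)c(Br)c1Br | target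

Total step count: 4. Longest linear sequence: 4 steps, from 2,2'-oxydiphenol 1.

Steps most likely to fail

Step 3 (Proposed new method). The substitution may stall after the first bromine on the increasingly deactivated benzodioxole ring. The ring differentiation may also be lost if acid or a stray nucleophile opens the ketal, or if bromine adds across the dienone. The fallback uses known chemistry only; it sets out from 6 and comes back at 10. One hydroxyl of 6 is sulfonylated statistically (MsCl, 1.0 equiv, Et3N, CH2Cl2, −20 °C) to give 2,4-dibromo-6-(3,5-dibromo-2-hydroxyphenoxy)phenyl methanesulfonate F1, with recovered 6 and bis-mesylate recycled. The open positions of both rings are meta to their oxygen substituent, and a meta sulfonate deactivates far more than a meta hydroxyl. Br2 with catalytic FeBr3 in 1,2-dichloroethane at 50 °C should therefore brominate only the free-phenol ring, giving 2,4-dibromo-6-(2,3,4,5-tetrabromo-6-hydroxyphenoxy)phenyl methanesulfonate F2. NaOH in aqueous methanol at 60 °C then cleaves the sulfonate to 10.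

Step 2. The aryloxy–iodine intermediate may be intercepted by a second molecule or by acetate, or react at the bromine-bearing para carbon, instead of being closed by the neighbouring hydroxyl, which is flanked by bromine and weakly nucleophilic. The dienone may also dimerise. The fallback moves the dearomatisation one stage earlier; it sets out from dibromide 4 (isolated by running step 1 with two equivalents of bromine 2) and comes back at 10. The less hindered and more easily oxidised 4 is closed with PhI(OAc)2 in CH2Cl2 to racemic 5',6-dibromospiro[1,3-benzodioxole-2,1'-cyclohexa-3',5'-dien]-2'-one F3. Its three open benzodioxole positions are brominated with Br2/AgOCOCF3 to 4,5,5',6,7-pentabromospiro[1,3-benzodioxole-2,1'-cyclohexa-3',5'-dien]-2'-one F4. Na2S2O4 opens the ketal to 3,4,5,6-tetrabromo-2-(5-bromo-2-hydroxyphenoxy)phenol F5. One equivalent of Br2 in AcOH then places the last bromine ortho to the hydroxyl of ring A, the only activated position left, to give 10.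

Step 1. After the first bromine on each ring, substitution may drift to the positions para and ortho to the bridging oxygen, or run past four bromines, so that isomer mixtures form. The fallback replaces the single substrate-controlled operation by two isolated, reagent-directed stages; it sets out from 1 and comes back at 6. Benzyltrimethylammonium tribromide (2 equiv, CH2Cl2–MeOH, rt) brominates para to each hydroxyl, and dibromide 4 is isolated. N-Bromosuccinimide (2 equiv) with catalytic diisopropylamine in CH2Cl2 at 0 °C then delivers bromine to the carbon next to each hydroxyl through the hydrogen-bonded N-bromoamine. No compound outside the list is made (F0).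

Further compounds
F1 | step 3 | 2,4-dibromo-6-(3,5-dibromo-2-hydroxyphenoxy)phenyl methanesulfonate | CS(=O)(=O)Oc1c(Br)cc(Br)cc1Oc1cc(Br)cc(Br)c1O
F2 | step 3 | 2,4-dibromo-6-(2,3,4,5-tetrabromo-6-hydroxyphenoxy)phenyl methanesulfonate | CS(=O)(=O)Oc1c(Br)cc(Br)cc1Oc1c(O)c(Br)c(Br)c(Br)c1Br
F3 | step 2 | racemic 5',6-dibromospiro[1,3-benzodioxole-2,1'-cyclohexa-3',5'-dien]-2'-one | O=C1C=CC(Br)=CC12Oc3cc(Br)ccc3O2
F4 | step 2 | 4,5,5',6,7-pentabromospiro[1,3-benzodioxole-2,1'-cyclohexa-3',5'-dien]-2'-one | O=C1C=CC(Br)=CC12Oc3c(Br)c(Br)c(Br)c(Br)c3O2
F5 | step 2 | 3,4,5,6-tetrabromo-2-(5-bromo-2-hydroxyphenoxy)phenol | Oc1ccc(Br)cc1Oc1c(O)c(Br)c(Br)c(Br)c1Br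
F0 | step 1 | none | none
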